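**Retrosynthetic overview**
1. Ester C–O last: target ⇐ 6β-alcohol + 4-methoxybenzoyl chloride.
2. C5–H and C6–O ⇐ exo-face hydroboration of a C5=C6 alkene held on the finished 7-oxanorbornane; the C3 iodide left by the ring closure is removed afterwards.
3. Oxygen bridge (third ring) ⇐ iodoetherification of a 1β-hydroxy-eudesma-3,5-diene (C4–O bond; C4 fixed by the tether).
4. Dienol ⇐ 4-en-3-one: Δ1 dehydrogenation, epoxidation anti to the angular methyl, reductive epoxide opening (1β-OH), dienyl triflate formation and reduction.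
5. Decalin ⇐ (+)-dihydrocarvone (ring B, chiral pool) + ethyl vinyl ketone: intermolecular Michael addition makes C1–C10 and sets C10, aldol closes ring A. Ring order: B → A → oxygen bridge.

Convention and assumption: eudesmane numbering (decalin C1–C10, methyls on C4 and C10, isopropyl on C7); α = face of the C10 methyl, β = the opposite face; commercial (+)-dihydrocarvone (5R, mixture of C2 epimers) is the starting material. Target = (1R,4S,5R,6R,7S,10S).

**Step 1**
Reactants: 1 (+)-dihydrocarvone; 2 ethyl vinyl ketone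
Product: 4 cis-ketol 5α-hydroxy-eudesm-11-en-3-one (4β-CH3,7β-isopropenyl,10α-CH3), via Michael diketone 3 (not isolated)
Conditions: KOH (0.1 equiv), EtOH–Et2O, −10 → 0 °C; ketol crystallized
Reagents that add atoms: none
Why: Robinson annulation, first stage: the more substituted enolate of 1 adds to 2 in an intermolecular Michael reaction by axial attack through a chair with the isopropenyl group equatorial, which places the C10 methyl trans to the isopropenyl group (10-epi series), and the 1,5-diketone closes by intramolecular aldol addition to the crystalline ketol, whose crystallization removes the minor C10 epimer.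

**Step 2**
Reactants: 4 cis-ketol
Product: 5 (−)-10-epi-α-cyperone
Conditions: KOH, EtOH, reflux
Reagents that add atoms: none
Why: Base-mediated E1cB dehydration of the β-hydroxy ketone (aldol condensation) gives the conjugated enone and erases the provisional C4 and C5 centres while C7 and C10 are untouched.

**Step 3**
Reactants: 5 (−)-10-epi-α-cyperone
Product: 6 11,12-dihydro-10-epi-α-cyperone
Conditions: H2 (1 atm), RhCl(PPh3)3 (5 mol %), toluene–EtOH, rt
Reagents that add atoms: none
Why: Homogeneous hydrogenation with RhCl(PPh3)3 reduces the unhindered 1,1-disubstituted alkene and leaves the tetrasubstituted conjugated enone alone; no new stereocentre.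

**Step 4**
Reactants: 6 11,12-dihydro-10-epi-α-cyperone
Product: 10 eudesma-1,4-dien-3-one (7β-iPr,10α-CH3), via lithium dienolate 7 (not isolated), via selenide 8 (not isolated), via selenoxide 9 (not isolated)
Conditions: LiN(iPr)2, THF, −78 °C; PhSeCl, −78 °C; then 30% H2O2, pyridine, CH2Cl2, 0 °C → rt
Reagents that add atoms: none
Why: Kinetic deprotonation at C2 gives the cross-conjugated dienolate, α-selenenylation and selenoxide syn-elimination (only C1 carries β-hydrogens) install the Δ1 double bond regiospecifically.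

**Step 5**
Reactants: 10 eudesma-1,4-dien-3-one
Product: 11 1β,2β-epoxy-eudesm-4-en-3-one (7β-iPr,10α-CH3)
Conditions: 30% H2O2, NaOH (aq), MeOH, 0 °C
Reagents that add atoms: hydrogen peroxide, OO
Why: Weitz–Scheffer nucleophilic epoxidation attacks only the less substituted Δ1 bond (C5 of Δ4 is fully substituted) and from the face anti to the angular methyl, as in steroidal 1,4-dien-3-ones, setting C1–O β.

**Step 6**
Reactants: 11 1β,2β-epoxy-eudesm-4-en-3-one
Product: 12 1β-hydroxy-eudesm-4-en-3-one (7β-iPr,10α-CH3)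
Conditions: SmI2 (2.2 equiv), THF–MeOH, −90 °C
Reagents that add atoms: none
Why: Single-electron reduction of the α,β-epoxy ketone cleaves the C2–O bond to the β-hydroxy ketone with C1 unchanged, and the low temperature with MeOH as proton source avoids enone reduction and dehydration.

**Step 7**
Reactants: 12 1β-hydroxy-eudesm-4-en-3-one
Product: 13 1β-(tert-butyldimethylsilyloxy)-eudesm-4-en-3-one (7β-iPr,10α-CH3)
Conditions: TBSOTf, 2,6-lutidine, CH2Cl2, −78 → 0 °C
Reagents that add atoms: tert-butyldimethylsilyl triflate, CC(C)(C)[Si](C)(C)OS(=O)(=O)C(F)(F)F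
Why: Silyl triflate silylation protects the hindered axial alcohol so that it is neither triflated nor eliminated in the next step.

**Step 8**
Reactants: 13 1β-silyloxy enone
Product: 14 1β-(tert-butyldimethylsilyloxy)-eudesma-3,5-dien-3-yl triflate (7β-iPr,10α-CH3)
Conditions: Tf2O, 2,6-di-tert-butyl-4-methylpyridine, CH2Cl2, 0 °C → rt
Reagents that add atoms: triflic anhydride, FC(F)(F)S(=O)(=O)OS(=O)(=O)C(F)(F)F
Why: O-triflation of the enone carbonyl followed by loss of the γ-proton at C6 under a non-nucleophilic base gives the thermodynamic heteroannular dienyl triflate, as with steroidal 4-en-3-ones.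

**Step 9**
Reactants: 14 dienyl triflate
Product: 15 1β-(tert-butyldimethylsilyloxy)-eudesma-3,5-diene (7β-iPr,10α-CH3)
Conditions: Pd(OAc)2 (5 mol %), PPh3, Bu3N, HCO2H, DMF, 60 °C
Reagents that add atoms: none
Why: Palladium-catalysed formate reduction (oxidative addition of the vinyl triflate to zerovalent palladium formed in situ, formate-to-hydride exchange, reductive elimination) replaces OTf by H without moving the diene.

**Step 10**
Reactants: 15 silyloxy diene
Product: 16 eudesma-3,5-dien-1β-ol (7β-iPr,10α-CH3)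
Conditions: Bu4NF, THF, rt → 45 °C
Reagents that add atoms: none
Why: Fluoride-mediated desilylation frees the 1β-hydroxyl under non-acidic conditions that the diene tolerates.

**Step 11**
Reactants: 16 eudesma-3,5-dien-1β-ol
Product: 17 3α-iodo-1β,4β-epoxy-eudesm-5-ene (7β-iPr,10α-CH3)
Conditions: N-iodosuccinimide, NaHCO3 (buffer), MeCN, −20 → 0 °C, dark
Reagents that add atoms: N-iodosuccinimide, O=C1CCC(=O)N1I
Why: Iodoetherification: iodine adds to the diene terminus C3, and the allylic cation is captured at C4 by the 1β-hydroxyl, which can reach C4 only from the β face (C4–O β, C4 methyl α), while capture at C6 would require a bridgehead alkene, so the C5=C6 bond is kept.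

**Step 12**
Reactants: 17 iodo ether alkene
Product: 19 3α-iodo-1β,4β-epoxy-5βH-eudesman-6β-ol (7β-iPr,10α-CH3), via alkylborane 18 (not isolated)
Conditions: BH3·THF, THF, 0 °C → rt; then NaOH (aq), 30% H2O2, 0 °C
Reagents that add atoms: hydrogen peroxide, OO
Why: Hydroboration–oxidation adds H and B syn with boron on the less substituted C6, from the exo (β) face of the oxanorbornane because the endo face of C5 is blocked by the C2–C3 bridge, the endo iodide and the α C10 methyl, so H5β and 6β-OH (the trans ring fusion) are set under kinetic control and oxidation proceeds with retention.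

**Step 13**
Reactants: 19 iodo alcohol
Product: 20 1β,4β-epoxy-5βH-eudesman-6β-ol (7β-iPr,10α-CH3)
Conditions: Bu3SnH, AIBN (cat.), toluene, 80 °C
Reagents that add atoms: none
Why: Radical chain dehalogenation removes the iodide; it is run after the hydroboration so that the C3 radical has no homoallylic double bond onto which it could rearrange.

**Step 14**
Reactants: 20 epoxy alcohol; 21 4-methoxybenzoyl chloride
Product: 22 target ester
Conditions: DMAP, Et3N, CH2Cl2, rt → 40 °C
Reagents that add atoms: none
Why: DMAP-catalysed acyl transfer through the acylpyridinium ion esterifies the hindered secondary alcohol at oxygen, so no stereocentre is touched.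

**Compound list**
1 | (+)-dihydrocarvone, (2R,5R)-2-methyl-5-(prop-1-en-2-yl)cyclohexan-1-one (major epimer drawn) | O=C1C[C@H](C(C)=C)CC[C@H]1C | starting material
2 | ethyl vinyl ketone (pent-1-en-3-one) | CCC(=O)C=C | starting material
3 | (2R,5R)-2-methyl-2-(3-oxopentyl)-5-(prop-1-en-2-yl)cyclohexan-1-one | O=C1C[C@H](C(C)=C)CC[C@]1(C)CCC(=O)CC | intermediate
4 | cis-fused ketol, 5α-hydroxy-eudesm-11-en-3-one (4β-CH3, 7β-isopropenyl, 10α-CH3; C4/C5 assigned by analogy and erased in step 2) | C1[C@H](C(C)=C)CC[C@]2(C)CCC(=O)[C@H](C)[C@]12O | intermediate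
5 | (−)-10-epi-α-cyperone, (4aR,7R)-1,4a-dimethyl-7-(prop-1-en-2-yl)-4,4a,5,6,7,8-hexahydronaphthalen-2(3H)-one | C1[C@H](C(C)=C)CC[C@]2(C)CCC(=O)C(C)=C12 | intermediate
6 | 11,12-dihydro-10-epi-α-cyperone, eudesm-4-en-3-one (7β-iPr, 10α-CH3) | C1[C@H](C(C)C)CC[C@]2(C)CCC(=O)C(C)=C12 | intermediate
7 | lithium eudesma-2,4-dien-3-olate (7β-iPr, 10α-CH3) | C1[C@H](C(C)C)CC[C@]2(C)CC=C(O[Li])C(C)=C12 | intermediate
8 | 2β-(phenylselanyl)-eudesm-4-en-3-one (7β-iPr, 10α-CH3) | C1[C@H](C(C)C)CC[C@]2(C)C[C@H]([Se]c3ccccc3)C(=O)C(C)=C12 | intermediate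
9 | selenoxide of 8 | C1[C@H](C(C)C)CC[C@]2(C)C[C@H]([Se](=O)c3ccccc3)C(=O)C(C)=C12 | intermediate
10 | eudesma-1,4-dien-3-one (7β-iPr, 10α-CH3) | C1[C@H](C(C)C)CC[C@]2(C)C=CC(=O)C(C)=C12 | intermediate
11 | 1β,2β-epoxy-eudesm-4-en-3-one (7β-iPr, 10α-CH3) | C1[C@H](C(C)C)CC[C@]2(C)[C@@H]3O[C@@H]3C(=O)C(C)=C12 | intermediate
12 | 1β-hydroxy-eudesm-4-en-3-one (7β-iPr, 10α-CH3) | C1[C@H](C(C)C)CC[C@]2(C)[C@H](O)CC(=O)C(C)=C12 | intermediate
13 | 1β-(tert-butyldimethylsilyloxy)-eudesm-4-en-3-one (7β-iPr, 10α-CH3) | C1[C@H](C(C)C)CC[C@]2(C)[C@H](O[Si](C)(C)C(C)(C)C)CC(=O)C(C)=C12 | intermediate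
14 | 1β-(tert-butyldimethylsilyloxy)-eudesma-3,5-dien-3-yl triflate (7β-iPr, 10α-CH3) | C1[C@H](C(C)C)CC[C@]2(C)[C@H](O[Si](C)(C)C(C)(C)C)CC(OS(=O)(=O)C(F)(F)F)=C(C)C=12 | intermediate
15 | 1β-(tert-butyldimethylsilyloxy)-eudesma-3,5-diene (7β-iPr, 10α-CH3) | C1[C@H](C(C)C)CC[C@]2(C)[C@H](O[Si](C)(C)C(C)(C)C)CC=C(C)C=12 | intermediate
16 | eudesma-3,5-dien-1β-ol (7β-iPr, 10α-CH3) | C1[C@H](C(C)C)CC[C@]2(C)[C@H](O)CC=C(C)C=12 | intermediate
17 | 3α-iodo-1β,4β-epoxy-eudesm-5-ene (7β-iPr, 10α-CH3, 4α-CH3) | C1[C@H](C(C)C)CC[C@]2(C)[C@H]3C[C@H]([C@](C)(O3)C=12)I | intermediate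
18 | (3α-iodo-1β,4β-epoxy-5βH-eudesman-6β-yl)borane | B[C@@H]1[C@H](C(C)C)CC[C@]2(C)[C@H]3C[C@H]([C@](C)(O3)[C@@H]12)I | intermediate
19 | 3α-iodo-1β,4β-epoxy-5βH-eudesman-6β-ol (7β-iPr, 10α-CH3) | O[C@@H]1[C@H](C(C)C)CC[C@]2(C)[C@H]3C[C@H]([C@](C)(O3)[C@@H]12)I | intermediate
20 | 1β,4β-epoxy-5βH-eudesman-6β-ol (7β-iPr, 10α-CH3) | O[C@@H]1[C@H](C(C)C)CC[C@]2(C)[C@H]3CC[C@](C)(O3)[C@@H]12 | intermediate
21 | 4-methoxybenzoyl chloride | COc1ccc(C(=O)Cl)cc1 | starting material
22 | (1R,4S,5R,6R,7S,10S)-1,4-epoxyeudesman-6-yl 4-methoxybenzoate | COc1ccc(C(=O)O[C@@H]2[C@H](C(C)C)CC[C@]3(C)[C@H]4CC[C@](C)(O4)[C@@H]23)cc1 | target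

**Totals**
Total step count: 14. Longest linear sequence: 14 steps (from 1; 2 and 21 are bought).

**Three steps most likely to fail**

Step 1. The facial selectivity of the Michael addition is only moderate and the ketol yield is modest. Fallback, setting out from 1: condensation with (S)-1-phenylethylamine (toluene, TsOH cat., Dean–Stark) gives the imine F1. Its secondary enamine tautomer adds to 2 (THF, rt → 40 °C) on the face chosen by the auxiliary, which here matches the substrate preference, to give the Michael imine F2. Hydrolysis with aqueous AcOH releases diketone 3, where the route is rejoined; 3 is then closed and dehydrated with KOH/EtOH to 4 and 5.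

Step 11. The closure builds a strained bridged allylic ether; the iodo-allyl cation may instead lose a proton to a triene, or the ether may reopen. Fallback, setting out from 16: a radical–polar crossover hydroalkoxylation with [N,N′-bis(3,5-di-tert-butylsalicylidene)-1,2-cyclohexanediaminato]cobalt (divalent cobalt, 5 mol %), N-fluoro-2,4,6-trimethylpyridinium tetrafluoroborate and PhSiH3 in PhCF3 at rt. Hydrogen-atom transfer to C3 gives the allyl radical, which is oxidized to the cation and trapped at C4 by the 1β-hydroxyl, giving directly the iodine-free ether alkene F3. Hydroboration of F3 under the step 12 conditions gives the alkylborane F4 and, after oxidation, alcohol 20, where the route is rejoined (step 13 is then not needed).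

Step 12. Borane must reach the exo face next to the β-isopropyl group while the trans ring fusion is created; boron may also add at C5 and open the ether by β-elimination. Fallback, setting out from 17: mCPBA (NaHCO3, CH2Cl2, 0 °C) epoxidizes C5=C6 from the exo face to the epoxide F5. Reductive radical opening with Cp2TiCl generated catalytically (Cp2TiCl2, Mn, 2,4,6-collidine hydrochloride, 1,4-cyclohexadiene, THF; trivalent titanium) breaks the C5–O bond to the tertiary C5 radical, which takes a hydrogen atom on its exo face and gives 19, where the route is rejoined.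

**Further compounds**
F1 | step 1 | (S)-1-phenylethylamine imine of (+)-dihydrocarvone | C[C@H](N=C1C[C@H](C(C)=C)CC[C@H]1C)c1ccccc1
F2 | step 1 | (S)-1-phenylethylamine imine of diketone 3 (ring C=N) | C[C@H](N=C1C[C@H](C(C)=C)CC[C@]1(C)CCC(=O)CC)c1ccccc1
F3 | step 11 | 1β,4β-epoxy-eudesm-5-ene (7β-iPr, 10α-CH3, 4α-CH3) | C1[C@H](C(C)C)CC[C@]2(C)[C@H]3CC[C@](C)(O3)C=12
F4 | step 11 | (1β,4β-epoxy-5βH-eudesman-6β-yl)borane | B[C@@H]1[C@H](C(C)C)CC[C@]2(C)[C@H]3CC[C@](C)(O3)[C@@H]12
F5 | step 12 | 3α-iodo-1β,4β:5β,6β-diepoxy-eudesmane (7β-iPr, 10α-CH3) | O1[C@@H]2[C@H](C(C)C)CC[C@]3(C)[C@H]4C[C@H]([C@](C)(O4)[C@@]123)I
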